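**Retrosynthetic overview**
1. Target 13 ⇐ N-oxidation of pyridine 12 ⇐ alkene hydrogenation ⇐ cross-metathesis of the (5S)-5-allyl-tetrahydroquinoline 9 with 4-phenylbut-1-ene.
2. 9 ⇐ enantioselective, desymmetrising Ni(0)/NHC/Al C–H cyclisation of the achiral bis-allyl pyridine 8; this one operation closes the carbocycle by forming the C8–C8a bond and sets the C5 stereocentre.
3. Enabling feature: C8a–H is the only C–H of the pyridine ring (C2 bears Me, C3 and C4 bear OMe) and lies next to the Lewis-basic N1, where aluminium can bind and activate it. In addition, the two CH2 arms on C5 (C6–C7–C8 of the carbocycle and the first three carbons of the phenylpentyl chain) can both be drawn as allyl groups, so C5 can start as a prochiral diallyl carbon.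
4. 8 ⇐ secondary-alkyl Negishi coupling of 5-bromo-3,4-dimethoxy-2-methylpyridine 4 (from pyridone 1 by bromination, POCl3, NaOMe) with the zinc reagent derived from hepta-1,6-dien-4-ol.
5. Ring order: the pyridine ring is bought intact; the carbocycle is formed last, in the key step.

Key step: step 6

Assumption: the sense of induction of the chiral NHC in step 6 cannot be predicted reliably, so the ligand antipode found to give (5S)-9 is the one specified; compounds 1, 5 and 10 are taken as commercial.

Step 1
Reactants: 1 3-methoxy-2-methylpyridin-4(1H)-one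
Product: 2 5-bromo-3-methoxy-2-methylpyridin-4(1H)-one
Conditions: NBS (1.05 equiv), MeCN, 0 °C → rt
Reagents that add atoms: N-bromosuccinimide, O=C1CCC(=O)N1Br
Why: Electrophilic aromatic bromination of a 4-pyridone goes to the positions ortho to the carbonyl (C3/C5), and since C3 carries OMe only C5 can react.

Step 2
Reactants: 2 5-bromo-3-methoxy-2-methylpyridin-4(1H)-one
Product: 3 5-bromo-4-chloro-3-methoxy-2-methylpyridine
Conditions: POCl3 (3 equiv), toluene, 100 °C; then ice-water
Reagents that add atoms: phosphoryl chloride, O=P(Cl)(Cl)Cl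
Why: Deoxychlorination of a 4-pyridone with POCl3 (O-phosphorylation, then chloride addition–elimination at C4) is standard and leaves the aryl bromide and the methyl ether untouched.

Step 3
Reactants: 3 5-bromo-4-chloro-3-methoxy-2-methylpyridine
Product: 4 5-bromo-3,4-dimethoxy-2-methylpyridine
Conditions: NaOMe (2 equiv), MeOH, 80 °C (sealed vessel)
Reagents that add atoms: sodium methoxide, C[O-].[Na+]
Why: Nucleophilic aromatic substitution (SNAr) by methoxide takes place only at C4, which is para to the ring nitrogen and flanked by the inductively activating bromine, whereas the C5 bromide is meta to nitrogen and inert.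

Step 4
Reactants: 5 hepta-1,6-dien-4-ol
Product: 6 4-bromohepta-1,6-diene
Conditions: CBr4 (1.2 equiv), PPh3 (1.25 equiv), CH2Cl2, 0 °C → rt
Reagents that add atoms: carbon tetrabromide, BrC(Br)(Br)Br
Why: Appel reaction, in which the alkoxyphosphonium ion of the secondary alcohol is displaced by bromide (SN2) under neutral conditions that leave both terminal alkenes untouched; the carbinol carbon is not a stereocentre.

Step 5
Reactants: 6 4-bromohepta-1,6-diene; 4 5-bromo-3,4-dimethoxy-2-methylpyridine
Product: 8 5-(hepta-1,6-dien-4-yl)-3,4-dimethoxy-2-methylpyridine, via hepta-1,6-dien-4-ylzinc bromide 7 (not isolated)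
Conditions: 6, Zn dust (activated), LiCl, THF, 40 °C; then 4, Pd(OAc)2 (2 mol %), CPhos (4 mol %), THF/toluene, rt
Reagents that add atoms: none
Why: Negishi cross-coupling of a secondary alkylzinc halide (from LiCl-promoted zinc insertion) with a heteroaryl bromide, in which the CPhos ligand makes reductive elimination faster than β-hydride elimination so that the unrearranged branched product forms; the new ring-attached carbon carries two identical allyl groups and is not yet a stereocentre.

Step 6
Reactants: 8 5-(hepta-1,6-dien-4-yl)-3,4-dimethoxy-2-methylpyridine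
Product: 9 (5S)-3,4-dimethoxy-2-methyl-5-(prop-2-en-1-yl)-5,6,7,8-tetrahydroquinoline
Conditions: Ni(cod)2 (10 mol %), bulky C2-symmetric chiral NHC (ANIPE type, 10 mol %), AlMe3 (40 mol %), toluene, 80 °C
Reagents that add atoms: none
Why: Proposed new method: AlMe3 bound to N1 acidifies the adjacent C8a–H, Ni(0)–NHC coordinates one allyl C=C, and ligand-to-ligand hydrogen transfer moves that hydrogen to the internal alkene carbon (C7) to give a seven-membered aryl–Ni–alkyl nickelacycle with nickel on the terminal carbon, from which C(sp2)–C(sp3) reductive elimination forms the C8–C8a bond. The closest known reaction type is the Ni(0)/bulky-NHC/aluminium-Lewis-acid-catalysed endo-selective intramolecular alkene hydroheteroarylation (C–H cyclisation) of pyridines and pyridones, including enantioselective versions that create the stereocentre at the alkene carbon; new here is its use at a pyridine C–H alpha to nitrogen together with selection between two enantiotopic allyl arms. The carbocycle (C4a–C5–C6–C7–C8–C8a) closes in a formal 6-endo-trig, anti-Markovnikov mode. The C5 stereocentre is set by catalyst control, since the chiral pocket of the NHC decides which of the two enantiotopic allyl groups enters the nickelacycle while the spectator allyl group sits pseudo-equatorial. Site selectivity is secured because C8a–H is the only ring C–H, endo over 5-exo closure is enforced by the bulky NHC that places nickel on the terminal carbon, and a second cyclisation is impossible for lack of another C–H, so the remaining allyl group survives as the handle for the side chain.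

Step 7
Reactants: 9 (5S)-3,4-dimethoxy-2-methyl-5-(prop-2-en-1-yl)-5,6,7,8-tetrahydroquinoline; 10 4-phenylbut-1-ene
Product: 11 (5S)-3,4-dimethoxy-2-methyl-5-[(2E)-5-phenylpent-2-en-1-yl]-5,6,7,8-tetrahydroquinoline
Conditions: Hoveyda–Grubbs II (5 mol %), 10 (4 equiv), CH2Cl2, 40 °C
Reagents that add atoms: none
Why: Olefin cross-metathesis between two unhindered terminal alkenes, driven by loss of ethylene and an excess of 10; the E/Z ratio is irrelevant because the alkene is reduced in step 8, and C5 is not touched.

Step 8
Reactants: 11 (5S)-3,4-dimethoxy-2-methyl-5-[(2E)-5-phenylpent-2-en-1-yl]-5,6,7,8-tetrahydroquinoline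
Product: 12 (5R)-3,4-dimethoxy-2-methyl-5-(5-phenylpentyl)-5,6,7,8-tetrahydroquinoline
Conditions: H2 (1 atm), 5% Pt/C, EtOAc, rt
Reagents that add atoms: none
Why: Heterogeneous catalytic hydrogenation of the 1,2-disubstituted alkene, with platinum instead of palladium to suppress double-bond migration towards C5, so the stereocentre is retained (the descriptor changes from S to R only because the CIP priorities change on saturation) while the pyridine and phenyl rings stay intact under neutral conditions.

Step 9
Reactants: 12 (5R)-3,4-dimethoxy-2-methyl-5-(5-phenylpentyl)-5,6,7,8-tetrahydroquinoline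
Product: 13 (5R)-3,4-dimethoxy-2-methyl-5-(5-phenylpentyl)-5,6,7,8-tetrahydroquinoline 1-oxide
Conditions: mCPBA (1.1 equiv), CH2Cl2, 0 °C → rt
Reagents that add atoms: 3-chloroperoxybenzoic acid, O=C(OO)c1cccc(Cl)c1
Why: Peracid N-oxidation of an electron-rich pyridine nitrogen, the only readily oxidisable site once the alkene is gone, which does not affect C5.

**Compound list**
1 | 3-methoxy-2-methylpyridin-4(1H)-one | COc1c(C)[nH]ccc1=O | starting material
2 | 5-bromo-3-methoxy-2-methylpyridin-4(1H)-one | COc1c(C)[nH]cc(Br)c1=O | intermediate
3 | 5-bromo-4-chloro-3-methoxy-2-methylpyridine | COc1c(C)ncc(Br)c1Cl | intermediate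
4 | 5-bromo-3,4-dimethoxy-2-methylpyridine | COc1c(OC)c(C)ncc1Br | intermediate
5 | hepta-1,6-dien-4-ol | C=CCC(O)CC=C | starting material
6 | 4-bromohepta-1,6-diene | C=CCC(Br)CC=C | intermediate
7 | hepta-1,6-dien-4-ylzinc bromide (not isolated) | C=CCC([Zn]Br)CC=C | intermediate
8 | 5-(hepta-1,6-dien-4-yl)-3,4-dimethoxy-2-methylpyridine (achiral) | COc1c(OC)c(C)ncc1C(CC=C)CC=C | intermediate
9 | (5S)-3,4-dimethoxy-2-methyl-5-(prop-2-en-1-yl)-5,6,7,8-tetrahydroquinoline | COc1c(OC)c(C)nc2c1[C@H](CC=C)CCC2 | intermediate
10 | 4-phenylbut-1-ene | C=CCCc1ccccc1 | starting material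
11 | (5S)-3,4-dimethoxy-2-methyl-5-[(2E)-5-phenylpent-2-en-1-yl]-5,6,7,8-tetrahydroquinoline | COc1c(OC)c(C)nc2c1[C@H](C/C=C/CCc1ccccc1)CCC2 | intermediate
12 | (5R)-3,4-dimethoxy-2-methyl-5-(5-phenylpentyl)-5,6,7,8-tetrahydroquinoline | COc1c(OC)c(C)nc2c1[C@H](CCCCCc1ccccc1)CCC2 | intermediate
13 | (5R)-3,4-dimethoxy-2-methyl-5-(5-phenylpentyl)-5,6,7,8-tetrahydroquinoline 1-oxide | COc1c(OC)c(C)[n+]([O-])c2c1[C@H](CCCCCc1ccccc1)CCC2 | target

**Step count**
Total steps: 9. Longest linear sequence: 8 steps (steps 1–3 and 5–9; step 4 is a one-step side branch).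

**Steps most likely to fail**

Step 6 (proposed new method). The cyclisation may discriminate poorly between the two enantiotopic allyl arms, may divert to 5-exo closure or terminal-alkene isomerisation, or may stall if aluminium on N1 hinders nickel insertion into the neighbouring C–H. The fallback uses known chemistry, sets out from 4 and comes back at 12. Bromine–magnesium exchange of 4 with iPrMgCl·LiCl (THF, 0 °C) should give (4,5-dimethoxy-6-methylpyridin-3-yl)magnesium chloride F1, which would open glutaric anhydride (−40 °C) to 5-(4,5-dimethoxy-6-methylpyridin-3-yl)-5-oxopentanoic acid F2. A silver-catalysed decarboxylative intramolecular Minisci cyclisation (AgNO3 cat., (NH4)2S2O8, TFA, MeCN/H2O, 70 °C) would close the same C8–C8a bond, the primary alkyl radical attacking the protonated pyridine at its only free position, to give 3,4-dimethoxy-2-methyl-7,8-dihydroquinolin-5(6H)-one F3. CeCl3-promoted addition of (5-phenylpentyl)magnesium bromide F4 (from (5-bromopentyl)benzene and Mg) should give the racemic tertiary alcohol 3,4-dimethoxy-2-methyl-5-(5-phenylpentyl)-5,6,7,8-tetrahydroquinolin-5-ol F5. Acid-catalysed dehydration (TsOH, toluene, reflux) would give 3,4-dimethoxy-2-methyl-5-(5-phenylpentyl)-7,8-dihydroquinoline F6. Iridium-catalysed asymmetric hydrogenation of this cyclic trisubstituted aryl alkene (cationic Ir complex of a chiral P,N ligand, BArF counter-ion, H2 50 bar, CH2Cl2) would then set C5 and deliver 12, which rejoins the route at step 9.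

Step 5. Zinc insertion into the secondary bromide may be sluggish, and β-hydride elimination or chain-walking at the secondary alkyl–palladium stage may give isomerised or reduced products. The fallback builds the diallyl carbon by polar additions, setting out from 4 and coming back at 8. The arylmagnesium chloride F1 (made as above) would be quenched with DMF to give 4,5-dimethoxy-6-methylpyridine-3-carbaldehyde F7. Allylmagnesium bromide (THF, −78 °C) should give racemic 1-(4,5-dimethoxy-6-methylpyridin-3-yl)but-3-en-1-ol F8, and SOCl2 (CH2Cl2, 0 °C) would convert it into racemic 5-(1-chlorobut-3-en-1-yl)-3,4-dimethoxy-2-methylpyridine F9, used at once after cold neutralisation. Coupling of this activated secondary pyridylmethyl chloride with allylmagnesium bromide (THF, −20 °C) should give 8, which continues with step 6.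

Step 7. The ruthenium carbene may be deactivated by coordination of the pyridine nitrogen, and statistical homodimerisation may consume the allyl compound. The fallback avoids metathesis, setting out from 9 and coming back at 12. Hydroboration of the allyl group with 9-BBN-H (THF, rt) should give 9-{3-[(5R)-3,4-dimethoxy-2-methyl-5,6,7,8-tetrahydroquinolin-5-yl]propyl}-9-borabicyclo[3.3.1]nonane F10. Alkyl–alkyl Suzuki–Miyaura coupling of F10 with (2-bromoethyl)benzene (Pd(OAc)2, PCy3, K3PO4·H2O, THF, rt) would give 12 directly, so step 8 is bypassed and the route continues with step 9.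

**Further compounds**
F1 | step 6 | (4,5-dimethoxy-6-methylpyridin-3-yl)magnesium chloride | COc1c(OC)c(C)ncc1[Mg]Cl
F2 | step 6 | 5-(4,5-dimethoxy-6-methylpyridin-3-yl)-5-oxopentanoic acid | COc1c(OC)c(C)ncc1C(=O)CCCC(=O)O
F3 | step 6 | 3,4-dimethoxy-2-methyl-7,8-dihydroquinolin-5(6H)-one | COc1c(OC)c(C)nc2c1C(=O)CCC2
F4 | step 6 | (5-phenylpentyl)magnesium bromide | Br[Mg]CCCCCc1ccccc1
F5 | step 6 | rac-3,4-dimethoxy-2-methyl-5-(5-phenylpentyl)-5,6,7,8-tetrahydroquinolin-5-ol | COc1c(OC)c(C)nc2c1C(O)(CCCCCc1ccccc1)CCC2
F6 | step 6 | 3,4-dimethoxy-2-methyl-5-(5-phenylpentyl)-7,8-dihydroquinoline | COc1c(OC)c(C)nc2c1C(CCCCCc1ccccc1)=CCC2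
F7 | step 5 | 4,5-dimethoxy-6-methylpyridine-3-carbaldehyde | COc1c(OC)c(C)ncc1C=O
F8 | step 5 | rac-1-(4,5-dimethoxy-6-methylpyridin-3-yl)but-3-en-1-ol | COc1c(OC)c(C)ncc1C(O)CC=C
F9 | step 5 | rac-5-(1-chlorobut-3-en-1-yl)-3,4-dimethoxy-2-methylpyridine | COc1c(OC)c(C)ncc1C(Cl)CC=C
F10 | step 7 | 9-{3-[(5R)-3,4-dimethoxy-2-methyl-5,6,7,8-tetrahydroquinolin-5-yl]propyl}-9-borabicyclo[3.3.1]nonane | COc1c(OC)c(C)nc2c1[C@H](CCCB1C3CCCC1CCC3)CCC2
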